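**Plan**

- Retrosynthetic cuts: the Z-cinnamate (Cα=Cβ by Ando olefination, then the C18–O acyl bond); C13–C14 (enol triflate/vinyl coupling); C9–C11 (radical conjugate addition); C8–OH and C9–Br (bromohydrin of a C8=C9 alkene).
- Ring A: quaternary C4 carries CH3 and a one-carbon oxygenated branch (C18) next to the ring CH2 C3. C18 is therefore read as a former ring atom lying between C4 and C3 in a 1-methylcycloheptene oxide; a 1,2-shift of C3 from C18 to C4 contracts that ring to the cyclohexane and pushes C18 out as CHO.
- The cycloheptene is cut at C4=C18 (ring-closing metathesis) and at C10–C1 and C10–C20 (two enolate alkylations), which leads back to (S)-carvone, whose ring is ring B.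
- Forward order: carvone (ring B) → C10 quaternary centre → seven-membered ring → epoxide → ring contraction (ring A, C4) → C9 ketone removed with alkene transposition → C8/C9 functionalised → diene side chain → ester.
- Stereochemistry: C5 from (S)-carvone; C10 by alkylation anti to the isopropenyl group; C4 by epoxidation anti to C20 followed by the stereospecific shift; C8 and C9 by trans-diaxial bromohydrin opening and radical addition anti to C20 and 8-OH; the Z-alkene by Ando olefination.

Key step: step 5

Remark: labdane numbering is used (C17 = CH3 on C8, C18 = CH2O on C4, C19 = CH3 on C4, C20 = CH3 on C10); the target is taken exactly as drawn, (4S,5S,8R,9R,10R), i.e. a trans-decalin with 4-CH3 and 8-OH cis to C20 and with C18 and the C9 chain trans to C20.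

**Route**

Step 1
Reactants: 1 (S)-(+)-carvone
Product: 2 6-methylcarvone (mainly the epimer with 6-CH3 trans to isopropenyl)
Conditions: LiN(i-Pr)2, THF, −78 °C; MeI, −78 → 0 °C
Reagents that add atoms: iodomethane, CI
Why: Kinetic deprotonation at the α′ carbon C6 of the enone and SN2 methylation (enolate alkylation); this centre is enolised again in step 2, so its configuration does not matter.

Step 2
Reactants: 2 6-methylcarvone; 3 5-iodopent-1-ene
Product: 4 6-methyl-6-(pent-4-enyl)carvone (pentenyl trans, methyl cis to isopropenyl)
Conditions: LiN(i-Pr)2, THF, −78 °C; 3, DMPU, −78 °C → rt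
Reagents that add atoms: none
Why: Enolate alkylation of the fully substituted lithium enolate, in which the iodide should approach the face opposite the neighbouring isopropenyl group, so the chain ends trans and the methyl cis to it, which fixes C10.

Step 3
Reactants: 4 6-methyl-6-(pent-4-enyl)carvone
Product: 5 trans-fused bicyclic dienone (ring B cyclohexenone fused to a 1-methylcycloheptene, C4=C18)
Conditions: second-generation Grubbs catalyst (cat.), toluene, 80 °C
Reagents that add atoms: none
Why: Ring-closing metathesis between the monosubstituted and the 1,1-disubstituted alkene should close the seven-membered ring with loss of ethene, the conjugated enone alkene staying out.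

Step 4
Reactants: 5 bicyclic dienone
Product: 6 C4–C18 epoxide (oxygen trans to C20, cis to H5)
Conditions: mCPBA, NaHCO3, CH2Cl2, 0 °C
Reagents that add atoms: 3-chloroperoxybenzoic acid, OOC(=O)c1cccc(Cl)c1
Why: Prilezhaev epoxidation should select the electron-rich trisubstituted alkene over the enone and the face opposite the C10 methyl, which lies gauche over the other face of C4.

Step 5
Reactants: 6 C4–C18 epoxide
Product: 7 keto aldehyde (trans-decalin; C4 bears CHO trans and CH3 cis to C20; ring B enone intact)
Conditions: MeAl(OAr)2 (Ar = 4-bromo-2,6-di-tert-butylphenyl, MABR), CH2Cl2, −78 °C; dilute HCl work-up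
Reagents that add atoms: none
Why: The bulky aluminium Lewis acid binds the epoxide oxygen and weakens the tertiary C4–O bond; as positive charge builds at C4, the ring bond C18–C3 shifts to C4 on the face opposite the departing oxygen and C18 becomes the aldehyde carbon. The closest known reaction type is the Meinwald (semipinacol) rearrangement of 1-methylcycloalkene oxides to ring-contracted 1-methylcycloalkanecarbaldehydes. Ring A is formed by this 1,2-shift, which contracts the cycloheptane to the cyclohexane, and not by a cyclisation. The one new stereocentre, C4, is set stereospecifically: C3 enters anti to oxygen, so the formyl group should end on the former epoxide face (trans to C20) and the methyl cis to C20, while C5 and C10 are untouched. The step needs shift of the ring carbon in preference to the hydride on C18 and to proton loss; the bulky aluminium phenoxide is known to favour alkyl over hydride shift, and relief of cycloheptane strain works in the same direction.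

Step 6
Reactants: 7 keto aldehyde
Product: 8 hydroxy enone (C18 primary alcohol)
Conditions: NaBH4, MeOH–CH2Cl2, −78 °C
Reagents that add atoms: none
Why: Hydride reduction of the aldehyde should be much faster than 1,2-reduction of the enone carbonyl, which is flanked by quaternary C10.

Step 7
Reactants: 8 hydroxy enone
Product: 9 C18 tert-butyldimethylsilyl ether of the enone
Conditions: TBSCl, imidazole, DMF, rt
Reagents that add atoms: tert-butyldimethylsilyl chloride, C[Si](C)(Cl)C(C)(C)C
Why: Standard silylation of a primary alcohol; the ether should survive the hydride, base, radical and palladium steps that follow.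

Step 8
Reactants: 9 silyl ether enone
Product: 11 C9 enol triflate (C8=C9, OTf on C9), via lithium enolate 10 (not isolated)
Conditions: LiBH(s-Bu)3, THF, −78 °C; then PhNTf2, −78 °C → rt
Reagents that add atoms: N-phenylbis(trifluoromethanesulfonimide), O=S(=O)(N(c1ccccc1)S(=O)(=O)C(F)(F)F)C(F)(F)F
Why: Conjugate reduction of the β-unsubstituted enone by the hindered borohydride (as with carvone itself) gives the C8–C9 enolate regiospecifically, which is O-triflated.

Step 9
Reactants: 11 C9 enol triflate
Product: 12 C8=C9 alkene (CH3 on C8, H on C9)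
Conditions: Pd(OAc)2 (cat.), PPh3, HCO2H, Bu3N, DMF, 60 °C
Reagents that add atoms: none
Why: Palladium-catalysed formate reduction of the enol triflate replaces OTf by H without moving the double bond.

Step 10
Reactants: 12 C8=C9 alkene
Product: 13 bromohydrin (8-OH cis to C20, 9-Br trans to C20, trans-diaxial)
Conditions: NBS, acetone–H2O, 0 °C, dark
Reagents that add atoms: N-bromosuccinimide, O=C1CCC(=O)N1Br; water, O
Why: Bromohydrin formation: the bromonium ion should form on the face anti to C20 and be opened by water at tertiary C8 from the C20 face, the trans-diaxial (Fürst–Plattner) and Markovnikov mode, which sets C8.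

Step 11
Reactants: 13 bromohydrin; 14 methyl vinyl ketone
Product: 15 methyl ketone (9-(3-oxobutyl) chain trans to C20 and to 8-OH)
Conditions: (Me3Si)3SiH (slow addition), AIBN (cat.), excess 14, toluene, 80 °C
Reagents that add atoms: none
Why: Giese radical conjugate addition: the secondary C9 radical should add to the enone from the face opposite the two flanking axial groups (C20 on C10 and OH on C8), which sets C9 with the chain axial.

Step 12
Reactants: 15 methyl ketone
Product: 16 side-chain enol triflate (C13–OTf, C13=C16H2)
Conditions: LiN(i-Pr)2 (2.2 equiv), THF, −78 °C; PhNTf2, −78 → 0 °C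
Reagents that add atoms: N-phenylbis(trifluoromethanesulfonimide), O=S(=O)(N(c1ccccc1)S(=O)(=O)C(F)(F)F)C(F)(F)F
Why: Kinetic deprotonation of the methyl ketone at CH3 (the hindered tertiary alcohol is carried as its lithium alkoxide) and O-triflation give the terminal enol triflate.

Step 13
Reactants: 16 side-chain enol triflate
Product: 17 diene silyl ether (13(16),14-diene, 8-OH free, C18–OTBS)
Conditions: Pd(PPh3)4 (cat.), LiCl, tributyl(vinyl)stannane, THF, 65 °C
Reagents that add atoms: tributyl(vinyl)stannane, C=C[Sn](CCCC)(CCCC)CCCC
Why: Stille coupling of an enol triflate with a vinylstannane is the standard entry to 2-substituted 1,3-dienes.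

Step 14
Reactants: 17 diene silyl ether
Product: 18 diene diol (8-hydroxy-labda-13(16),14-dien-18-ol in the target configuration)
Conditions: Bu4NF, THF, rt
Reagents that add atoms: none
Why: Fluoride-mediated desilylation frees the primary alcohol and leaves the tertiary alcohol and the diene alone.

Step 15
Reactants: 18 diene diol; 19 diphenylphosphonoacetic acid
Product: 20 C18 diphenylphosphonoacetate
Conditions: DCC, DMAP (cat.), CH2Cl2, 0 °C → rt
Reagents that add atoms: none
Why: Steglich esterification should acylate only the primary alcohol, since the axial tertiary 8-OH is too hindered.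

Step 16
Reactants: 20 C18 diphenylphosphonoacetate; 21 4-(tert-butyldimethylsilyloxy)benzaldehyde
Product: 22 C18 (Z)-4-(tert-butyldimethylsilyloxy)cinnamate
Conditions: NaH, THF, −78 °C; then 21, −78 → −20 °C, dark
Reagents that add atoms: none
Why: Ando variant of the Horner–Wadsworth–Emmons reaction, in which the diaryl phosphonate should give the kinetic (Z)-cinnamate; the phosphonate CH2 is far more acidic than the tertiary alcohol.

Step 17
Reactants: 22 silyl-protected (Z)-cinnamate
Product: 23 target, 8-hydroxy-labda-13(16),14-dien-18-yl (Z)-4-hydroxycinnamate, (4S,5S,8R,9R,10R)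
Conditions: Bu4NF, AcOH, THF, 0 °C, dark
Reagents that add atoms: none
Why: Buffered fluoride cleaves the aryl silyl ether at low temperature and should neither touch the ester nor isomerise the Z-alkene.

**Compound list**

1 | (S)-(+)-carvone, (5S)-2-methyl-5-(prop-1-en-2-yl)cyclohex-2-en-1-one | O=C1C(C)=CC[C@H](C(C)=C)C1 | starting material
2 | 6-methylcarvone, mainly 6-CH3 trans to isopropenyl | O=C1C(C)=CC[C@H](C(C)=C)[C@H]1C | intermediate
3 | 5-iodopent-1-ene | C=CCCCI | starting material
4 | 6-methyl-6-(pent-4-enyl)carvone, pentenyl trans and methyl cis to isopropenyl | O=C1C(C)=CC[C@H](C(C)=C)[C@@]1(C)CCCC=C | intermediate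
5 | trans-fused 2,5,9a-trimethyl-4,4a,7,8,9,9a-hexahydrobenzo[7]annulen-1-one (4a-H trans to 9a-CH3) | O=C1[C@]2(C)CCCC=C(C)[C@H]2CC=C1C | intermediate
6 | epoxide of 5 at the cycloheptene double bond, oxygen trans to the angular methyl | O=C1[C@]2(C)CCC[C@@H]3O[C@]3(C)[C@H]2CC=C1C | intermediate
7 | trans-fused 1,4a,6-trimethyl-5-oxo-1,2,3,4,4a,5,8,8a-octahydronaphthalene-1-carbaldehyde (CHO trans, 1-CH3 cis to 4a-CH3) | O=C1[C@]2(C)CCC[C@](C)(C=O)[C@H]2CC=C1C | intermediate
8 | hydroxy enone, the C18 alcohol of 7 | O=C1[C@]2(C)CCC[C@](C)(CO)[C@H]2CC=C1C | intermediate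
9 | C18 tert-butyldimethylsilyl ether of 8 | O=C1[C@]2(C)CCC[C@](C)(CO[Si](C)(C)C(C)(C)C)[C@H]2CC=C1C | intermediate
10 | lithium C8–C9 enolate of the saturated ketone | [Li+].[O-]C1=C(C)CC[C@@H]2[C@@](C)(CO[Si](C)(C)C(C)(C)C)CCC[C@@]12C | intermediate
11 | C9 enol triflate (C8=C9) | FC(F)(F)S(=O)(=O)OC1=C(C)CC[C@@H]2[C@@](C)(CO[Si](C)(C)C(C)(C)C)CCC[C@@]12C | intermediate
12 | C8=C9 alkene, trans-decalin with C18–OTBS | CC1=C[C@]2(C)CCC[C@](C)(CO[Si](C)(C)C(C)(C)C)[C@H]2CC1 | intermediate
13 | bromohydrin, 8-OH cis and 9-Br trans to C20 | Br[C@@H]1[C@]2(C)CCC[C@](C)(CO[Si](C)(C)C(C)(C)C)[C@H]2CC[C@@]1(C)O | intermediate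
14 | methyl vinyl ketone | CC(=O)C=C | starting material
15 | methyl ketone, 9-(3-oxobutyl) chain trans to C20 | CC(=O)CC[C@@H]1[C@]2(C)CCC[C@](C)(CO[Si](C)(C)C(C)(C)C)[C@H]2CC[C@@]1(C)O | intermediate
16 | side-chain enol triflate | C=C(OS(=O)(=O)C(F)(F)F)CC[C@@H]1[C@]2(C)CCC[C@](C)(CO[Si](C)(C)C(C)(C)C)[C@H]2CC[C@@]1(C)O | intermediate
17 | 18-O-TBS ether of 8-hydroxy-labda-13(16),14-dien-18-ol | C=CC(=C)CC[C@@H]1[C@]2(C)CCC[C@](C)(CO[Si](C)(C)C(C)(C)C)[C@H]2CC[C@@]1(C)O | intermediate
18 | 8-hydroxy-labda-13(16),14-dien-18-ol (target configuration) | C=CC(=C)CC[C@@H]1[C@]2(C)CCC[C@](C)(CO)[C@H]2CC[C@@]1(C)O | intermediate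
19 | diphenylphosphonoacetic acid, 2-(diphenoxyphosphoryl)acetic acid | OC(=O)CP(=O)(Oc1ccccc1)Oc1ccccc1 | starting material
20 | C18 diphenylphosphonoacetate of 18 | C=CC(=C)CC[C@@H]1[C@]2(C)CCC[C@](C)(COC(=O)CP(=O)(Oc3ccccc3)Oc3ccccc3)[C@H]2CC[C@@]1(C)O | intermediate
21 | 4-(tert-butyldimethylsilyloxy)benzaldehyde | O=Cc1ccc(O[Si](C)(C)C(C)(C)C)cc1 | starting material
22 | C18 (Z)-4-(tert-butyldimethylsilyloxy)cinnamate of 18 | C=CC(=C)CC[C@@H]1[C@]2(C)CCC[C@](C)(COC(=O)/C=C\c3ccc(O[Si](C)(C)C(C)(C)C)cc3)[C@H]2CC[C@@]1(C)O | intermediate
23 | 8-hydroxy-labda-13(16),14-dien-18-yl (Z)-4-hydroxycinnamate, (4S,5S,8R,9R,10R) | C=CC(=C)CC[C@@H]1[C@]2(C)CCC[C@](C)(COC(=O)/C=C\c3ccc(O)cc3)[C@H]2CC[C@@]1(C)O | target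

**Step count**

Total steps: 17. Longest linear sequence: 17 steps from (S)-carvone.

**Three steps most likely to fail, each with a fallback**

Step 5 (key step). The risk is that the hydride on C18 shifts in place of the ring bond (giving the cycloheptanone), or that a proton is lost to an allylic alcohol. The fallback is a halide-mediated semipinacol route with double inversion. It sets out from dienone 5. NBS in aqueous acetone should give the bromohydrin F1 (OH on C4 cis to C20, Br on C18 trans). K2CO3 in MeOH closes it to the diastereomeric epoxide F2, with oxygen cis to C20. LiBr–HMPA in hot benzene should open F2 at the tertiary carbon with inversion to the lithium bromo alkoxide F3. In F3 the ring bond C18–C3 displaces bromide from the backside, and this second inversion leads to the same aldehyde 7, where the route is rejoined.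

Step 11. The risk is hydrogen transfer to the hindered C9 radical before it adds to the enone, or addition from the C20 face. The fallback sets out from bromohydrin 13 and uses a chain allyl transfer that needs no hydride donor. Keck allylation (allyltributylstannane, AIBN, benzene, 80 °C) should give the 9-allyl compound F4. Ozonolysis with NaBH4 work-up gives the primary alcohol F5, and I2, PPh3 and imidazole give the iodide F6. Coupling of F6 with buta-1,3-dien-2-ylmagnesium chloride (from chloroprene and Mg) under Li2CuCl4 catalysis should give diene 17 directly, so steps 12 and 13 are replaced as well.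

Step 2. The risk is slow C-alkylation of the fully substituted enolate by an unactivated primary iodide, with O-alkylation and proton transfer competing. The fallback sets out from 2. Alkylation with the far more reactive allyl bromide (same facial preference) gives 6-allyl-6-methylcarvone F7. Chemoselective hydroboration of the monosubstituted alkene with 9-BBN gives the alkylborane F8. B-alkyl Suzuki coupling of F8 with vinyl bromide (PdCl2(dppf), K3PO4, THF–H2O) returns 4.

**Further compounds**

F1 | step 5 | bromohydrin of 5 (tertiary OH cis to the angular methyl, secondary Br trans) | O=C1[C@]2(C)CCC[C@H](Br)[C@@](C)(O)[C@H]2CC=C1C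
F2 | step 5 | epoxide diastereomeric to 6 (oxygen cis to the angular methyl) | O=C1[C@]2(C)CCC[C@H]3O[C@@]3(C)[C@H]2CC=C1C
F3 | step 5 | lithium alkoxide of the tertiary bromide formed from F2 (Br trans, O cis to the angular methyl) | O=C1[C@]2(C)CCC[C@@H]([O-])[C@](C)(Br)[C@H]2CC=C1C.[Li+]
F4 | step 11 | 9-allyl compound (allyl trans to C20, 8-OH cis) | C=CC[C@@H]1[C@]2(C)CCC[C@](C)(CO[Si](C)(C)C(C)(C)C)[C@H]2CC[C@@]1(C)O
F5 | step 11 | 9-(2-hydroxyethyl) compound | OCC[C@@H]1[C@]2(C)CCC[C@](C)(CO[Si](C)(C)C(C)(C)C)[C@H]2CC[C@@]1(C)O
F6 | step 11 | 9-(2-iodoethyl) compound | ICC[C@@H]1[C@]2(C)CCC[C@](C)(CO[Si](C)(C)C(C)(C)C)[C@H]2CC[C@@]1(C)O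
F7 | step 2 | 6-allyl-6-methylcarvone (allyl trans to isopropenyl) | O=C1C(C)=CC[C@H](C(C)=C)[C@@]1(C)CC=C
F8 | step 2 | B-alkyl-9-borabicyclo[3.3.1]nonane from F7 | O=C1C(C)=CC[C@H](C(C)=C)[C@@]1(C)CCCB1C2CCCC1CCC2
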